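**Plan**

- Retrosynthesis: the C5–C6 bond between the vinyl CH and the ketal carbon of the 3,6-dihydro-1,2-dioxine is cut first, giving an acyclic peroxy orthoester that ends in a (Z)-vinylsilane. The O–C bond of that orthoester is cut next (allylic hydroperoxide 10 + orthoester 13), then the C3–O bond (silyl dienal 4 + a hydroperoxide).
- Forward: Wittig reaction and semi-hydrogenation give dienal 4; asymmetric peroxidation, oxidation, esterification and unmasking give hydroperoxide 10; exchange with orthoester 13 brings in the C17 chain; the only ring, the 1,2-dioxine, is closed last.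
- Stereochemistry: C3 (S) comes from the aminocatalytic conjugate addition of the hydroperoxide. C6 (S) is set in the ring closure under control of C3, through a chair-like transition state with axial OMe and both carbon chains equatorial.
- Enabling feature: C6 of the dioxine ring carries two oxygen atoms (ring O1 and OMe), so it is an ester-level carbon that can be generated as a methoxy(peroxy)carbenium ion. It sits next to the ring C4=C5 double bond, which can be the trace of a vinylsilane that attacked through its silicon-bearing carbon.

Key step: step 10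

Assumption: the hydroperoxide adds to the iminium ion of 4 on the face remote from the diaryl(silyloxy)methyl group, as other nucleophiles do with this catalyst class; on that basis the (S)-catalyst is taken to give (S) at C3.

Step 1
Reactants: 1 3-(trimethylsilyl)prop-2-ynal; 2 (triphenylphosphoranylidene)acetaldehyde
Product: 3 (2E)-5-(trimethylsilyl)pent-2-en-4-ynal
Conditions: CH2Cl2, 0 °C to rt
Reagents that add atoms: none
Why: Wittig olefination with the stabilised formyl ylide should give the (E)-enal, the ynal being much more electrophilic than the product enal.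

Step 2
Reactants: 3 (2E)-5-(trimethylsilyl)pent-2-en-4-ynal
Product: 4 (2E,4Z)-5-(trimethylsilyl)penta-2,4-dienal
Conditions: H2 (1 atm), Pd/CaCO3 poisoned with Pb(OAc)2 (Lindlar catalyst), quinoline, EtOAc, 0 °C to rt, stopped after 1 equiv H2
Reagents that add atoms: none
Why: Lindlar semi-hydrogenation adds H2 syn to the silylalkyne on the poisoned Pd surface and should give the (4Z)-vinylsilane while the conjugated enal is left untouched.

Step 3
Reactants: 5 2,3-dimethylbut-2-ene
Product: 6 2-methoxypropan-2-yl hydroperoxide
Conditions: O3, MeOH/CH2Cl2, −78 °C; N2 purge; kept and used as a solution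
Reagents that add atoms: ozone [O-][O+]=O; methanol CO
Why: Criegee ozonolysis in methanol, in which the carbonyl oxide from the tetrasubstituted alkene is trapped by MeOH as the α-methoxy hydroperoxide and acetone is the other fragment.

Step 4
Reactants: 4 (2E,4Z)-5-(trimethylsilyl)penta-2,4-dienal; 6 2-methoxypropan-2-yl hydroperoxide
Product: 7 (3S,4Z)-3-[(2-methoxypropan-2-yl)peroxy]-5-(trimethylsilyl)pent-4-enal
Conditions: (S)-2-{bis[3,5-bis(trifluoromethyl)phenyl][(trimethylsilyl)oxy]methyl}pyrrolidine (10 mol %), PhCO2H (10 mol %), toluene, 0 °C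
Reagents that add atoms: none
Why: Iminium-catalysed asymmetric conjugate addition of a hydroperoxide to an enal (organocatalytic β-peroxidation), in which the diaryl(silyloxy)methyl group shields one face of the (E)-iminium ion so that the peroxide enters C3 from the open face to set (S), while the silyl group blocks the δ-carbon against 1,6-addition.

Step 5
Reactants: 7 (3S,4Z)-3-[(2-methoxypropan-2-yl)peroxy]-5-(trimethylsilyl)pent-4-enal
Product: 8 (3S,4Z)-3-[(2-methoxypropan-2-yl)peroxy]-5-(trimethylsilyl)pent-4-enoic acid
Conditions: NaClO2, NaH2PO4, 2-methylbut-2-ene, t-BuOH/H2O, 0 °C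
Reagents that add atoms: sodium chlorite [Na+].[O-]Cl=O
Why: Pinnick oxidation converts the aldehyde to the acid in a weakly acidic buffer, which avoids the base-induced β-elimination of the peroxide and should leave the vinylsilane and the peroxy ketal intact.

Step 6
Reactants: 8 (3S,4Z)-3-[(2-methoxypropan-2-yl)peroxy]-5-(trimethylsilyl)pent-4-enoic acid
Product: 9 methyl (3S,4Z)-3-[(2-methoxypropan-2-yl)peroxy]-5-(trimethylsilyl)pent-4-enoate
Conditions: Me3SiCHN2, MeOH/toluene, 0 °C
Reagents that add atoms: (trimethylsilyl)diazomethane C[Si](C)(C)C=[N+]=[N-]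
Why: Esterification with a diazoalkane proceeds without base or strong acid, so neither the β-peroxy ester nor the peroxy ketal is put at risk.

Step 7
Reactants: 9 methyl (3S,4Z)-3-[(2-methoxypropan-2-yl)peroxy]-5-(trimethylsilyl)pent-4-enoate
Product: 10 methyl (3S,4Z)-3-hydroperoxy-5-(trimethylsilyl)pent-4-enoate
Conditions: AcOH/THF/H2O, rt, trace of 2,6-di-tert-butyl-4-methylphenol
Reagents that add atoms: none
Why: Mild acid hydrolysis of the peroxy ketal (a ketal-type protecting group of hydroperoxides) frees the hydroperoxide without touching the C3–O bond, so the configuration is retained.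

Step 8
Reactants: 11 heptadecanenitrile
Product: 13 1,1,1-trimethoxyheptadecane, via methyl heptadecanimidate hydrochloride 12 (not isolated)
Conditions: HCl (g), MeOH (1.1 equiv), Et2O, 0 °C; then MeOH (excess), hexane, rt
Reagents that add atoms: methanol CO
Why: Pinner reaction, in which the nitrile gives the imidate hydrochloride and this is alcoholysed to the orthoester with loss of NH4Cl.

Step 9
Reactants: 10 methyl (3S,4Z)-3-hydroperoxy-5-(trimethylsilyl)pent-4-enoate; 13 1,1,1-trimethoxyheptadecane
Product: 14 methyl (3S,4Z)-3-[(1,1-dimethoxyheptadecyl)peroxy]-5-(trimethylsilyl)pent-4-enoate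
Conditions: 13 (1.5 equiv), pyridinium p-toluenesulfonate (5 mol %), 4 Å molecular sieves, CH2Cl2, 0 °C to rt; Et3N; chromatography on Et3N-treated silica
Reagents that add atoms: none
Why: Acid-catalysed orthoester exchange (the orthoester counterpart of peroxy ketal formation) replaces one OMe by the hydroperoxide O–H while the sieves take up the methanol, and the stereocentre is not involved.

Step 10
Reactants: 14 methyl (3S,4Z)-3-[(1,1-dimethoxyheptadecyl)peroxy]-5-(trimethylsilyl)pent-4-enoate
Product: 16 6-epi-chondrillin [methyl 2-[(3S,6S)-6-hexadecyl-6-methoxy-3,6-dihydro-1,2-dioxin-3-yl]acetate], via methoxy(peroxy)carbenium triflate 15 (not isolated)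
Conditions: Me3SiOSO2CF3 (0.2 equiv), 2,6-di-tert-butyl-4-methylpyridine (0.3 equiv), CH2Cl2, −78 °C; Et3N, then NaHCO3 (aq)
Reagents that add atoms: none
Why: Proposed new method: Me3SiOSO2CF3 silylates the more basic methoxy oxygen of the peroxy orthoester and expels MeOSiMe3 to leave the methoxy(peroxy)carbenium ion 15; the silicon-bearing carbon of the (Z)-vinylsilane attacks its cationic carbon, the charge building up on the neighbouring alkene carbon is stabilised by the β C–Si bond, and loss of the silyl group to triflate restores the C=C bond and the silyl triflate. The closest known reaction types are the vinylsilane-terminated cyclisation of oxocarbenium ions (silyl-Prins route to dihydropyrans) and the Lewis acid-mediated C–C bond formation of peroxycarbenium ions, made from peroxy ketals, with allylsilanes and silyl enol ethers; an ester-level cation with the peroxide in the tether has no precedent. The 1,2-dioxine closes in a 6-endo-trig mode with both former vinylsilane carbons in the ring, a geometry that only the (Z)-silane can reach. The new ketal centre is set under kinetic control by the existing peroxide-bearing stereocentre: in the chair-like transition state its CH2CO2Me group and the hexadecyl chain (anti to the O–O bond across the partial C–O double bond of the cation) lie equatorial and the methoxy group axial with anomeric assistance from the ring oxygen, which corresponds to the (6S) isomer with OMe cis to CH2CO2Me. The step needs bond formation at the ipso carbon (six-membered ring) and not at the β carbon (1,2-dioxolane), which the β-silicon effect secures, and it needs cyclisation to outrun Criegee-type O–O heterolysis of the activated peroxide and re-ionisation of the product ketal, for which the low temperature, the substoichiometric silyl triflate and the hindered pyridine base are chosen.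

**Compound list**

1 | 3-(trimethylsilyl)prop-2-ynal | C[Si](C)(C)C#CC=O | starting material
2 | (triphenylphosphoranylidene)acetaldehyde | O=CC=P(c1ccccc1)(c1ccccc1)c1ccccc1 | starting material
3 | (2E)-5-(trimethylsilyl)pent-2-en-4-ynal | C[Si](C)(C)C#C/C=C/C=O | intermediate
4 | (2E,4Z)-5-(trimethylsilyl)penta-2,4-dienal | C[Si](C)(C)/C=C\C=C\C=O | intermediate
5 | 2,3-dimethylbut-2-ene | CC(C)=C(C)C | starting material
6 | 2-methoxypropan-2-yl hydroperoxide | COC(C)(C)OO | intermediate
7 | (3S,4Z)-3-[(2-methoxypropan-2-yl)peroxy]-5-(trimethylsilyl)pent-4-enal | C[Si](C)(C)/C=C\[C@H](CC=O)OOC(C)(C)OC | intermediate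
8 | (3S,4Z)-3-[(2-methoxypropan-2-yl)peroxy]-5-(trimethylsilyl)pent-4-enoic acid | C[Si](C)(C)/C=C\[C@H](CC(=O)O)OOC(C)(C)OC | intermediate
9 | methyl (3S,4Z)-3-[(2-methoxypropan-2-yl)peroxy]-5-(trimethylsilyl)pent-4-enoate | C[Si](C)(C)/C=C\[C@H](CC(=O)OC)OOC(C)(C)OC | intermediate
10 | methyl (3S,4Z)-3-hydroperoxy-5-(trimethylsilyl)pent-4-enoate | C[Si](C)(C)/C=C\[C@H](CC(=O)OC)OO | intermediate
11 | heptadecanenitrile | CCCCCCCCCCCCCCCCC#N | starting material
12 | methyl heptadecanimidate hydrochloride (not isolated) | CCCCCCCCCCCCCCCCC(OC)=[NH2+].[Cl-] | intermediate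
13 | 1,1,1-trimethoxyheptadecane (trimethyl orthoheptadecanoate) | CCCCCCCCCCCCCCCCC(OC)(OC)OC | intermediate
14 | methyl (3S,4Z)-3-[(1,1-dimethoxyheptadecyl)peroxy]-5-(trimethylsilyl)pent-4-enoate | C[Si](C)(C)/C=C\[C@H](CC(=O)OC)OOC(OC)(OC)CCCCCCCCCCCCCCCC | intermediate
15 | methoxy(peroxy)carbenium triflate formed from 14 by loss of one methoxy group (not isolated) | C[Si](C)(C)/C=C\[C@H](CC(=O)OC)OOC(=[O+]C)CCCCCCCCCCCCCCCC.[O-]S(=O)(=O)C(F)(F)F | intermediate
16 | 6-epi-chondrillin, methyl 2-[(3S,6S)-6-hexadecyl-6-methoxy-3,6-dihydro-1,2-dioxin-3-yl]acetate | CCCCCCCCCCCCCCCC[C@@]1(OC)C=C[C@H](CC(=O)OC)OO1 | target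

**Step count and risks**

Total: 10 steps. Longest linear sequence: 8 steps (1, 2, 4, 5, 6, 7, 9, 10).

Steps most likely to fail:

1. Step 10 (Proposed new method). What may go wrong: Criegee-type heterolysis of the O–O bond in the cation with loss of methyl heptadecanoate; ionisation at the peroxide oxygen with loss of the hydroperoxide; capture by the weakly nucleophilic vinylsilane being too slow; epimerisation of the ketal centre through re-ionisation of the product. Fallback with known chemistry, in which the ring is closed by hemiketal formation instead; it sets out from 9 and comes back at 16. Iododesilylation of 9 with N-iodosuccinimide in MeCN should give, with retention, methyl (3S,4Z)-5-iodo-3-[(2-methoxypropan-2-yl)peroxy]pent-4-enoate F1. Stannylation with Me3SnSnMe3 and Pd(PPh3)4 should give methyl (3S,4Z)-3-[(2-methoxypropan-2-yl)peroxy]-5-(trimethylstannyl)pent-4-enoate F2. Stille acylation of F2 with heptadecanoyl chloride and PdCl2(PPh3)2 under neutral conditions should give the (Z)-enone methyl (3S,4Z)-3-[(2-methoxypropan-2-yl)peroxy]-6-oxodocos-4-enoate F3. AcOH/THF/H2O frees methyl (3S,4Z)-3-hydroperoxy-6-oxodocos-4-enoate F4, whose hydroperoxide adds to the cis-placed ketone to give the dioxinol methyl 2-[(3S)-6-hexadecyl-6-hydroxy-3,6-dihydro-1,2-dioxin-3-yl]acetate F5. Exchange of OH for OMe with TsOH in MeOH should give 16 together with its C6 epimer methyl 2-[(3S,6R)-6-hexadecyl-6-methoxy-3,6-dihydro-1,2-dioxin-3-yl]acetate F6, from which 16 is separated by chromatography.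

2. Step 4. What may go wrong: 1,6-addition or (Z) to (E) isomerisation of the silyl dienal under amine catalysis; closure of the β-peroxy enamine to the epoxide with loss of the alkoxide; poor facial selectivity on this extended substrate. Fallback that removes the (Z)-vinylsilane from the amine-catalysed step and carries the silylalkyne as its masked form; it sets out from 3 and 6 and comes back at 9. The same peroxidation run on enynal 3 should give (3S)-3-[(2-methoxypropan-2-yl)peroxy]-5-(trimethylsilyl)pent-4-ynal F7. Pinnick oxidation gives (3S)-3-[(2-methoxypropan-2-yl)peroxy]-5-(trimethylsilyl)pent-4-ynoic acid F8, and Me3SiCHN2 gives methyl (3S)-3-[(2-methoxypropan-2-yl)peroxy]-5-(trimethylsilyl)pent-4-ynoate F9. Semi-hydrogenation of F9 over Pd/CaCO3 poisoned with Pb(OAc)2 with quinoline, which a dialkyl peroxy ketal is expected to survive, gives 9.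

3. Step 9. What may go wrong: the exchange equilibrium stays on the side of the reactants; a second exchange puts two peroxy groups on one orthoester carbon; the mixed peroxy orthoester is hydrolysed during isolation. Fallback that replaces the exchange by an irreversible addition; it sets out from 13 and 10 and comes back at 14. Treatment of 13 with Me3SiOSO2CF3 and i-Pr2NEt removes one methoxy group and a proton to give the ketene acetal 1,1-dimethoxyheptadec-1-ene F10. Hydroperoxide 10 then adds across its electron-rich C=C bond (CH2Cl2, 0 °C, at most a trace of pyridinium p-toluenesulfonate) in the Markovnikov sense to give 14 without release of methanol.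

Further compounds
F1 | step 10 | methyl (3S,4Z)-5-iodo-3-[(2-methoxypropan-2-yl)peroxy]pent-4-enoate | I/C=C\[C@H](CC(=O)OC)OOC(C)(C)OC
F2 | step 10 | methyl (3S,4Z)-3-[(2-methoxypropan-2-yl)peroxy]-5-(trimethylstannyl)pent-4-enoate | C[Sn](C)(C)/C=C\[C@H](CC(=O)OC)OOC(C)(C)OC
F3 | step 10 | methyl (3S,4Z)-3-[(2-methoxypropan-2-yl)peroxy]-6-oxodocos-4-enoate | CCCCCCCCCCCCCCCCC(=O)/C=C\[C@H](CC(=O)OC)OOC(C)(C)OC
F4 | step 10 | methyl (3S,4Z)-3-hydroperoxy-6-oxodocos-4-enoate | CCCCCCCCCCCCCCCCC(=O)/C=C\[C@H](CC(=O)OC)OO
F5 | step 10 | methyl 2-[(3S)-6-hexadecyl-6-hydroxy-3,6-dihydro-1,2-dioxin-3-yl]acetate | CCCCCCCCCCCCCCCCC1(O)C=C[C@H](CC(=O)OC)OO1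
F6 | step 10 | methyl 2-[(3S,6R)-6-hexadecyl-6-methoxy-3,6-dihydro-1,2-dioxin-3-yl]acetate | CCCCCCCCCCCCCCCC[C@]1(OC)C=C[C@H](CC(=O)OC)OO1
F7 | step 4 | (3S)-3-[(2-methoxypropan-2-yl)peroxy]-5-(trimethylsilyl)pent-4-ynal | C[Si](C)(C)C#C[C@H](CC=O)OOC(C)(C)OC
F8 | step 4 | (3S)-3-[(2-methoxypropan-2-yl)peroxy]-5-(trimethylsilyl)pent-4-ynoic acid | C[Si](C)(C)C#C[C@H](CC(=O)O)OOC(C)(C)OC
F9 | step 4 | methyl (3S)-3-[(2-methoxypropan-2-yl)peroxy]-5-(trimethylsilyl)pent-4-ynoate | C[Si](C)(C)C#C[C@H](CC(=O)OC)OOC(C)(C)OC
F10 | step 9 | 1,1-dimethoxyheptadec-1-ene | CCCCCCCCCCCCCCCC=C(OC)OC
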